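**Plan**

- Retrosynthesis: C1–OH and C12–OH go back to a ring A 1-en-3-one and a C12 ketone. C13–C16 is cut next (ring D, 5-exo-dig closure of a C13 radical onto a C8 propargyl group). C8–C9 and C13–C14 are then cut together (intramolecular Diels–Alder). Last come C9–C10 with the lactone C–O bond, and C4–C18 and C5–C6 on a p-quinone monoketal.
- Forward: ring A comes from an aromatic salicylate by dearomatisation. The chain C7–C6–C8(=C14)–C15–C16≡C17 is joined at C5. The lactone and the C9=C11–C12=C13 diene are built at C10. Rings B and C then close in one step, ring D last.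
- Enabling feature: ring C is a cyclohexane whose oxygen (C12) is para to the quaternary C8 and whose C14 is a bare CH2. That is the adduct of a 2-oxy-diene C9=C11–C12(O)=C13 with the 1,1-disubstituted alkene C8=C14. C9 and C8 are also the two ends of the C10–C5–C6 chain, so one cycloaddition closes rings B and C together.
- Stereochemistry: C5 and C6 come from a Michael addition controlled by a chiral lithium amide. C4 and C10 are set by attack anti to the C5 side chain. C8 and C9 are set in the cycloaddition under control of C10, C5 and C6. C13 is fixed by the bridged ring. C12 and C1 are set by reagent approach from the β-face.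

Key step: step 12

Remark: the SMILES is read as the natural gibberellin series (19,10-lactone on the α-face, 1β-OH trans-diaxial to the lactone oxygen, axial 12α-OH, H5 and H9 β, C7 β); gibberellane numbering (C1–C19) is used for all ring compounds.

**Step 1**
Reactants: 1 3-chloro-2-(chloromethyl)prop-1-ene; 2 ethynyltrimethylsilane
Product: 4 2-(chloromethyl)-5-(trimethylsilyl)pent-1-en-4-yne, via alkynylmagnesium bromide 3 (not isolated)
Conditions: EtMgBr, THF, 0 °C to rt; then CuBr·SMe2 (5 mol%), 1 (3 equiv), THF, 0 °C to rt
Reagents that add atoms: none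
Why: Copper-catalysed coupling of an alkynyl Grignard reagent with an allylic chloride; the two allylic termini of 1 are equivalent, excess 1 suppresses double substitution, and no stereocentre is formed.

**Step 2**
Reactants: 4 2-(chloromethyl)-5-(trimethylsilyl)pent-1-en-4-yne
Product: 6 tert-butyl 3-methylidene-6-(trimethylsilyl)hex-5-ynoate, via allylmagnesium chloride 5 (not isolated)
Conditions: Mg, THF, 0 °C; then Boc2O, THF, −78 to 0 °C; aq. NH4Cl
Reagents that add atoms: di-tert-butyl dicarbonate, CC(C)(C)OC(=O)OC(=O)OC(C)(C)C
Why: Grignard formation and acylation by the dicarbonate (Grignard reaction); both CH2 termini of the 2-substituted allyl system are equivalent, so direct and allyl-transposed attack give the same β,γ-unsaturated ester.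

**Step 3**
Reactants: 7 methyl 2-hydroxy-5-methoxybenzoate
Product: 8 methyl 3,3-dimethoxy-6-oxocyclohexa-1,4-diene-1-carboxylate
Conditions: PhI(OAc)2, MeOH, 0 °C
Reagents that add atoms: methanol, CO
Why: Oxidative dearomatisation of a p-methoxyphenol by trivalent iodine in methanol gives the p-quinone monoketal; the ester makes the ring CH next to the ketal (future C5) a doubly activated acceptor carbon.

**Step 4**
Reactants: 6 tert-butyl 3-methylidene-6-(trimethylsilyl)hex-5-ynoate; 8 methyl 3,3-dimethoxy-6-oxocyclohexa-1,4-diene-1-carboxylate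
Product: 10 tert-butyl 2-[2,2-dimethoxy-6-(methoxycarbonyl)-5-oxocyclohex-3-en-1-yl]-3-methylidene-6-(trimethylsilyl)hex-5-ynoate (C5 and C6 as in the target; C4 epimers), via lithium dienolate 9 (not isolated)
Conditions: (R,R)-N,N′-bis(1-phenyl-2-piperidin-1-ylethyl)propane-1,3-diamine (1.05 equiv), n-BuLi (2.0 equiv), THF, 0 °C; 6, −78 °C; then 8, −78 °C; aq. NH4Cl (amine recovered by acid extraction)
Reagents that add atoms: none
Why: Proposed new method: Michael addition of a lithium ester dienolate held in a mixed aggregate with a C2-symmetric chiral lithium amide, in which the α-carbon (C6) attacks the doubly activated β-carbon (C5) of 8 through a lithium-bridged closed transition state; the aggregate screens one enolate face and the chelated β-keto ester orients the acceptor, so C6 and C5 are set together, α- rather than γ-attack is expected for the hard lithium dienolate at −78 °C, and C4 is left as an epimerisable β-keto ester centre; the closest known reaction type is the chiral-lithium-amide-mediated enantioselective conjugate addition of ester enolates and carboxylic acid enediolates to acyclic α,β-unsaturated esters, not yet shown with a quinone monoketal acceptor or a 3-methylidene ester donor.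

**Step 5**
Reactants: 10 Michael adduct
Product: 11 tert-butyl 2-[2,2-dimethoxy-6-(methoxycarbonyl)-6-methyl-5-oxocyclohex-3-en-1-yl]-3-methylidene-6-(trimethylsilyl)hex-5-ynoate
Conditions: MeI, K2CO3, acetone, rt
Reagents that add atoms: iodomethane, CI
Why: C-alkylation of the β-keto ester enolate; methyl iodide should enter anti to the bulky side chain on the neighbouring C5, which places C18 β and the ester carbon C19 α (cis to the side chain), and the weak base does not touch the ester α-hydrogen at C6.

**Step 6**
Reactants: 11 quaternary keto ester ketal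
Product: 12 tert-butyl 2-[6-(methoxycarbonyl)-6-methyl-2,5-dioxocyclohex-3-en-1-yl]-3-methylidene-6-(trimethylsilyl)hex-5-ynoate
Conditions: PPTS, acetone/H2O, rt
Reagents that add atoms: water, O
Why: Acid-catalysed hydrolysis of the quinone monoketal under buffered conditions that spare the tert-butyl ester and the C-silyl alkyne; the quaternary C4 prevents aromatisation of the ene-dione.

**Step 7**
Reactants: 12 ene-dione; 13 1,3-dithiane
Product: 17 tert-butyl 2-[5-(1,3-dithian-2-yl)-1-methyl-2,7-dioxo-6-oxabicyclo[3.2.1]oct-3-en-8-yl]-3-methylidene-6-(trimethylsilyl)hex-5-ynoate, via 2-lithio-1,3-dithiane 14 (not isolated), via dithianylcerium dichloride 15 (not isolated), via cerium alkoxide 16 (not isolated)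
Conditions: 13, n-BuLi, THF, −30 °C; CeCl3, −78 °C; then 12, −78 °C to rt; aq. NH4Cl
Reagents that add atoms: none
Why: Organocerium 1,2-addition of a formyl anion equivalent (non-basic, carbonyl-selective) to the less hindered C10 ketone (C3 is flanked by quaternary C4), anti to the C5 side chain, gives the axial 10α-alkoxide; this is 1,3-diaxial to the C19 methyl ester and should lactonise on warming, while the tert-butyl ester does not transesterify; this sets C10.

**Step 8**
Reactants: 17 dithianyl lactone
Product: 18 tert-butyl 2-[5-(1,3-dithian-2-yl)-1-methyl-2,7-dioxo-6-oxabicyclo[3.2.1]oct-3-en-8-yl]-3-methylidenehex-5-ynoate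
Conditions: TBAF, AcOH, THF, 0 °C
Reagents that add atoms: none
Why: Fluoride-mediated protodesilylation of the alkynylsilane, buffered with acetic acid so that the ester α-centre (C6) and the β-keto lactone are not exposed to base.

**Step 9**
Reactants: 18 terminal alkyne
Product: 19 tert-butyl 2-[5-formyl-1-methyl-2,7-dioxo-6-oxabicyclo[3.2.1]oct-3-en-8-yl]-3-methylidenehex-5-ynoate
Conditions: PhI(OCOCF3)2, MeCN/H2O (9:1), 0 °C
Reagents that add atoms: water, O
Why: Oxidative dithioacetal hydrolysis by trivalent iodine; the aldehyde (C9) sits on the quaternary C10 and has no α-hydrogen, so it can neither epimerise nor conjugate.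

**Step 10**
Reactants: 19 aldehyde; 20 1-chloro-3-(triphenyl-λ5-phosphanylidene)propan-2-one
Product: 21 tert-butyl 2-{5-[(1E)-4-chloro-3-oxobut-1-en-1-yl]-1-methyl-2,7-dioxo-6-oxabicyclo[3.2.1]oct-3-en-8-yl}-3-methylidenehex-5-ynoate
Conditions: toluene, 80 °C
Reagents that add atoms: none
Why: Wittig reaction with a stabilised acyl ylide gives the (E)-enone and brings in C11–C13 together with the C13 chlorine that later marks C13 as the radical site.

**Step 11**
Reactants: 21 chloromethyl enone
Product: 22 tert-butyl 2-{5-[(1E,3Z)-3-(tert-butyldimethylsilyloxy)-4-chlorobuta-1,3-dien-1-yl]-1-methyl-2,7-dioxo-6-oxabicyclo[3.2.1]oct-3-en-8-yl}-3-methylidenehex-5-ynoate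
Conditions: TBSOTf, Et3N, CH2Cl2, −78 to −20 °C
Reagents that add atoms: tert-butyldimethylsilyl trifluoromethanesulfonate, CC(C)(C)[Si](C)(C)OS(=O)(=O)C(F)(F)F
Why: Soft enolisation of the only enolisable position (C13; C10 is quaternary and the ring A enone has neither α- nor γ-hydrogens) gives the 2-silyloxy diene; the low temperature spares the tert-butyl ester, and the C12=C13 geometry is of no consequence later.

**Step 12**
Reactants: 22 chloro silyloxy diene
Product: 23 tetracyclic cycloadduct (rings B and C closed; C11=C12 tert-butyldimethylsilyl enol ether; C13 chloride cis to C10; C8 prop-2-ynyl; C7 tert-butyl ester; ring A 1-en-3-one 19,10-lactone)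
Conditions: toluene (0.005 M), BHT (cat.), N,O-bis(trimethylsilyl)acetamide (0.1 equiv), 170 °C, sealed tube
Reagents that add atoms: none
Why: Thermal, concerted but asynchronous [4+2] cycloaddition between the diene C9=C11–C12(OTBS)=C13 and the alkene C8=C14 (intramolecular Diels–Alder reaction; closest known type: thermal cyclisation of 2-silyloxy-1,3,8-nonatrienes with an unactivated 1,1-disubstituted alkene to angularly substituted cis-hydrindanes). Ring C closes as the six-membered cycloaddition ring, both new bonds forming suprafacially on each component, and ring B as the five-membered ring defined by the C10–C5–C6 tether, whose two ends C9 and C8 become bonded. C9 is controlled by C10: the alkene is delivered from the side of C5, and the conformer with the small lactone oxygen eclipsing C9=C11 and the C1 vinyl carbon turned away is favoured, so C11 ends syn to the lactone oxygen and H9 is β. C8 is controlled by the endo placement of the tether, which keeps the propargyl group exo (away from C12–OTBS) and gives the cis B/C fusion with C15 β, while the C6 ester lies on the face away from the diene. The step needs periselectivity (the ring A enone is one atom and the alkyne five atoms from the diene, so neither can close a viable ring, and high dilution suppresses intermolecular addition to the enone), regioselectivity (fixed by the tether) and the facial and ring-fusion selectivity just described; the C13 chloride configuration is erased in step 14. The trans-diequatorial placement of C9 and C6 on the rigid bicyclic lactone holds diene and alkene within bonding distance, which is what should let an unactivated alkene react.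

**Step 13**
Reactants: 23 cycloadduct
Product: 24 13-chloro-12-oxo-8-(prop-2-ynyl) tetracyclic 7-carboxylic acid (ring A 1-en-3-one 19,10-lactone)
Conditions: TFA/CH2Cl2 (1:4), H2O (2 equiv), 0 °C to rt
Reagents that add atoms: none
Why: Protonolysis of the silyl enol ether and acidolysis of the tert-butyl ester in one operation; the positions of the ketone (C12) and of the chlorine (C13) are fixed by the cycloaddition, and no acid-labile ring D alkene is present yet.

**Step 14**
Reactants: 24 α-chloro ketone
Product: 25 12-oxo-16-ene pentacyclic acid (ring D closed; ring A 1-en-3-one 19,10-lactone; 7-COOH)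
Conditions: Bu3SnH (syringe pump), AIBN, benzene, 80 °C
Reagents that add atoms: none
Why: α-Carbonyl radical cyclisation: chlorine abstraction gives the planar C13 radical, 5-exo-dig attack on the propargyl alkyne forms C13–C16, and the vinyl radical is reduced to the exocyclic methylene; only the cis-bridged bicyclo[3.2.1]octane can form, so C13 is set by the ring, and slow hydride addition favours cyclisation over direct reduction.

**Step 15**
Reactants: 25 12-ketone
Product: 26 12α-hydroxy-16-ene pentacyclic acid (ring A 1-en-3-one 19,10-lactone)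
Conditions: NaBH4, MeOH/CH2Cl2 (1:1), −78 °C; 1 M HCl work-up
Reagents that add atoms: none
Why: Without cerium salts NaBH4 reduces a saturated ketone faster than the hindered, conjugated ring A enone; hydride should attack C12 from the β-face because the axial α-trajectory is blocked by C10, which is syn-axial on ring C, giving the axial 12α-alcohol.

**Step 16**
Reactants: 26 enone alcohol
Product: 28 target (1β,12α-dihydroxy-3-oxo-16-ene 19,10-lactone 7-carboxylic acid), via 1β-boronate 27 (not isolated)
Conditions: CuCl (10 mol%), DPEphos (10 mol%), NaOt-Bu (1.2 equiv), B2pin2, MeOH, THF, rt; then NaBO3·4H2O, THF/H2O, rt; 1 M HCl to pH 3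
Reagents that add atoms: bis(pinacolato)diboron, CC1(C)OB(OC1(C)C)B1OC(C)(C)C(C)(C)O1 (boron of 27); sodium perborate, [Na+].[Na+].O[B-]1(O)OO[B-](O)(O)OO1 (oxygen on C1)
Why: Copper-catalysed conjugate borylation of the enone followed by oxidation (formal conjugate hydration); the boryl group should add axially to C1 from the β-face, anti to the α-lactone oxygen on C10, the oxidation goes with retention, and mild perborate avoids retro-aldol cleavage or dehydration of the β-hydroxy ketone.

**Compound list**

1 | 3-chloro-2-(chloromethyl)prop-1-ene | C=C(CCl)CCl | starting material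
2 | ethynyltrimethylsilane | C#C[Si](C)(C)C | starting material
3 | [(trimethylsilyl)ethynyl]magnesium bromide | C[Si](C)(C)C#C[Mg]Br | intermediate
4 | 2-(chloromethyl)-5-(trimethylsilyl)pent-1-en-4-yne | C=C(CCl)CC#C[Si](C)(C)C | intermediate
5 | [2-methylidene-5-(trimethylsilyl)pent-4-yn-1-yl]magnesium chloride | C=C(C[Mg]Cl)CC#C[Si](C)(C)C | intermediate
6 | tert-butyl 3-methylidene-6-(trimethylsilyl)hex-5-ynoate | CC(C)(C)OC(=O)CC(=C)CC#C[Si](C)(C)C | intermediate
7 | methyl 2-hydroxy-5-methoxybenzoate | COC(=O)c1cc(OC)ccc1O | starting material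
8 | methyl 3,3-dimethoxy-6-oxocyclohexa-1,4-diene-1-carboxylate | COC(=O)C1=CC(OC)(OC)C=CC1=O | intermediate
9 | lithium dienolate of 6 (in a mixed aggregate with the chiral lithium amide) | CC(C)(C)OC(O[Li])=CC(=C)CC#C[Si](C)(C)C | intermediate
10 | Michael adduct, β-keto ester (C4 epimers) | CC(C)(C)OC(=O)[C@H](C(=C)CC#C[Si](C)(C)C)[C@@H]1C(C(=O)OC)C(=O)C=CC1(OC)OC | intermediate
11 | C4-methylated keto ester ketal | CC(C)(C)OC(=O)[C@H](C(=C)CC#C[Si](C)(C)C)[C@@H]1[C@](C)(C(=O)OC)C(=O)C=CC1(OC)OC | intermediate
12 | ene-dione | CC(C)(C)OC(=O)[C@H](C(=C)CC#C[Si](C)(C)C)[C@@H]1[C@](C)(C(=O)OC)C(=O)C=CC1=O | intermediate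
13 | 1,3-dithiane | C1CSCSC1 | starting material
14 | 2-lithio-1,3-dithiane | [Li]C1SCCCS1 | intermediate
15 | dichloro(1,3-dithian-2-yl)cerium | Cl[Ce](Cl)C1SCCCS1 | intermediate
16 | C10 cerium alkoxide adduct | CC(C)(C)OC(=O)[C@H](C(=C)CC#C[Si](C)(C)C)[C@@H]1[C@](C)(C(=O)OC)C(=O)C=C[C@@]1(O[Ce](Cl)Cl)C1SCCCS1 | intermediate
17 | dithianyl enone lactone (C-silyl alkyne) | CC(C)(C)OC(=O)[C@H](C(=C)CC#C[Si](C)(C)C)[C@@H]1[C@@]2(C)C(=O)C=C[C@@]1(OC2=O)C1SCCCS1 | intermediate
18 | dithianyl enone lactone (terminal alkyne) | CC(C)(C)OC(=O)[C@H](C(=C)CC#C)[C@@H]1[C@@]2(C)C(=O)C=C[C@@]1(OC2=O)C1SCCCS1 | intermediate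
19 | C9 aldehyde | CC(C)(C)OC(=O)[C@H](C(=C)CC#C)[C@@H]1[C@@]2(C)C(=O)C=C[C@@]1(OC2=O)C=O | intermediate
20 | 1-chloro-3-(triphenyl-λ5-phosphanylidene)propan-2-one | ClCC(=O)C=P(c1ccccc1)(c1ccccc1)c1ccccc1 | starting material
21 | (E)-chloromethyl enone | CC(C)(C)OC(=O)[C@H](C(=C)CC#C)[C@@H]1[C@@]2(C)C(=O)C=C[C@@]1(OC2=O)/C=C/C(=O)CCl | intermediate
22 | (1E,3Z)-chloro silyloxy diene | CC(C)(C)OC(=O)[C@H](C(=C)CC#C)[C@@H]1[C@@]2(C)C(=O)C=C[C@@]1(OC2=O)/C=C/C(O[Si](C)(C)C(C)(C)C)=C/Cl | intermediate
23 | tetracyclic cycloadduct | C#CC[C@]12C[C@@H](Cl)C(O[Si](C)(C)C(C)(C)C)=C[C@H]1[C@]13OC(=O)[C@](C)(C(=O)C=C1)[C@H]3[C@@H]2C(=O)OC(C)(C)C | intermediate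
24 | 13-chloro-12-ketone 7-acid | C#CC[C@]12C[C@@H](Cl)C(=O)C[C@H]1[C@]13OC(=O)[C@](C)(C(=O)C=C1)[C@H]3[C@@H]2C(=O)O | intermediate
25 | 12-oxo-16-ene pentacyclic acid | C=C1C[C@]23C[C@H]1C(=O)C[C@H]2[C@]12OC(=O)[C@](C)(C(=O)C=C1)[C@H]2[C@@H]3C(=O)O | intermediate
26 | 12α-hydroxy-16-ene pentacyclic acid | C=C1C[C@]23C[C@H]1[C@@H](O)C[C@H]2[C@]12OC(=O)[C@](C)(C(=O)C=C1)[C@H]2[C@@H]3C(=O)O | intermediate
27 | 1β-(pinacolboryl) 3-ketone | C=C1C[C@]23C[C@H]1[C@@H](O)C[C@H]2[C@]12OC(=O)[C@](C)(C(=O)C[C@H]1B1OC(C)(C)C(C)(C)O1)[C@H]2[C@@H]3C(=O)O | intermediate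
28 | CNP0259985.1 | C=C1C[C@]23C[C@H]1[C@@H](O)C[C@H]2[C@]12OC(=O)[C@](C)(C(=O)C[C@H]1O)[C@H]2[C@@H]3C(=O)O | target

**Step count and risks**

Total step count: 16. Longest linear sequence: 15 steps (steps 1, 2 and 4–16).

Steps most likely to fail:

1. Step 4. The mixed aggregate may discriminate poorly between the faces of C5 or C6, the dienolate may react through its γ-carbon, or electron transfer to the quinoid acceptor may compete. The fallback moves the stereocontrol to a covalent auxiliary on the acceptor. It sets out from 8, which is trans-ketalised with threo-1,2-diphenylethane-1,2-diol (the enantiomer that delivers C5 as in the target; PPTS, benzene, methanol distilled off) to the chiral spiroketal F1. The achiral lithium enolate of 6 (LDA, THF, −78 °C) is added, with the phenyl groups of the auxiliary screening one face of C5, to give the adduct F2. Methylation (MeI, K2CO3, acetone) gives the quaternary keto ester F3, and hydrolysis (PPTS, acetone/H2O) releases the diol and returns to the route at 12.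

2. Step 12. The unactivated alkene may react too slowly at temperatures the silyl dienol ether, the allylic chloride and the tert-butyl ester tolerate, or the cis ring-fusion preference may erode at high temperature. The fallback replaces the pericyclic step by a metal-mediated stepwise [4+2] (oxidative cyclisation to a rhodacycle, then reductive elimination), which is known for unactivated diene–ene pairs; the alkyne is kept C-silylated to keep it away from the metal. It sets out from 17: dithioacetal hydrolysis as in step 9 gives the aldehyde F4, Wittig reaction with 20 gives the enone F5, and silylation as in step 11 gives the diene F6. [Rh(C8H14)2Cl]2 (monovalent rhodium, C8H14 = cyclooctene) with P[OCH(CF3)2]3 in THF at 55 °C should then give the cycloadduct F7. TBAF/AcOH removes both silyl groups to give the chloro ketone ester F8, and TFA returns to the route at 24.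

3. Step 14. The C13 radical may be reduced before it cyclises, because the reactive conformer needs the propargyl group axial on ring C, or the tin radical may attack the ring A enone. The fallback closes ring D by an ionic 5-exo-dig carbocyclisation of a regiodefined enol silane. It sets out from 24: reductive silylation (Zn, Me3SiCl, THF) uses the chlorine to give the C12=C13 trimethylsilyl enol ether (also a silyl ester) F9. Ph3PAuCl/AgSbF6 (monovalent gold, catalytic) in CH2Cl2/MeOH should then add C13 to the activated alkyne, and work-up returns to the route at 25.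

**Further compounds**

F1 | step 4 | methyl 8-oxo-trans-2,3-diphenyl-1,4-dioxaspiro[4.5]deca-6,9-diene-7-carboxylate (one enantiomer; the auxiliary is drawn without stereodescriptors in F1–F3) | COC(=O)C1=CC2(OC(c3ccccc3)C(c3ccccc3)O2)C=CC1=O
F2 | step 4 | Michael adduct carrying the diphenyldioxolane ketal (C4 epimers) | CC(C)(C)OC(=O)[C@H](C(=C)CC#C[Si](C)(C)C)[C@@H]1C(C(=O)OC)C(=O)C=CC12OC(c3ccccc3)C(c3ccccc3)O2
F3 | step 4 | C4-methylated keto ester carrying the diphenyldioxolane ketal | CC(C)(C)OC(=O)[C@H](C(=C)CC#C[Si](C)(C)C)[C@@H]1[C@](C)(C(=O)OC)C(=O)C=CC12OC(c3ccccc3)C(c3ccccc3)O2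
F4 | step 12 | C9 aldehyde with C-silyl alkyne | CC(C)(C)OC(=O)[C@H](C(=C)CC#C[Si](C)(C)C)[C@@H]1[C@@]2(C)C(=O)C=C[C@@]1(OC2=O)C=O
F5 | step 12 | (E)-chloromethyl enone with C-silyl alkyne | CC(C)(C)OC(=O)[C@H](C(=C)CC#C[Si](C)(C)C)[C@@H]1[C@@]2(C)C(=O)C=C[C@@]1(OC2=O)/C=C/C(=O)CCl
F6 | step 12 | chloro silyloxy diene with C-silyl alkyne | CC(C)(C)OC(=O)[C@H](C(=C)CC#C[Si](C)(C)C)[C@@H]1[C@@]2(C)C(=O)C=C[C@@]1(OC2=O)/C=C/C(O[Si](C)(C)C(C)(C)C)=C/Cl
F7 | step 12 | cycloadduct with C-silyl alkyne | C[Si](C)(C)C#CC[C@]12C[C@@H](Cl)C(O[Si](C)(C)C(C)(C)C)=C[C@H]1[C@]13OC(=O)[C@](C)(C(=O)C=C1)[C@H]3[C@@H]2C(=O)OC(C)(C)C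
F8 | step 12 | 13-chloro-12-ketone tert-butyl ester | C#CC[C@]12C[C@@H](Cl)C(=O)C[C@H]1[C@]13OC(=O)[C@](C)(C(=O)C=C1)[C@H]3[C@@H]2C(=O)OC(C)(C)C
F9 | step 14 | C12=C13 trimethylsilyl enol ether trimethylsilyl ester | C#CC[C@]12CC=C(O[Si](C)(C)C)C[C@H]1[C@]13OC(=O)[C@](C)(C(=O)C=C1)[C@H]3[C@@H]2C(=O)O[Si](C)(C)C
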